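**Plan**

1. The target is the meso (2S,3R,2'R,3'S) dimer of 7,4'-dihydroxyflavanone, joined C3–C3' with both rings 2,3-trans. It is achiral, so only relative configuration has to be set.
2. Cuts: the four O–benzyl bonds (protection); then, in both halves at once, the aryl ether bond O1–C8a and the bond C2–C3, which releases two molecules of a benzaldehyde and one symmetric 1,4-diketone; last the C3–C3' bond, which leads back to an acetophenone.
3. Enabling feature: each C4 carbonyl sits between the enolisable C3 and ring A, where it is ortho to C8a. With fluoride on C8a, the unit C3–C4–C4a–C8a is a 1,4-dipole (C3 donor, C8a acceptor) that can add across an aldehyde C=O.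
4. Forward: benzyl ether, oxidative enolate coupling (C3–C3' chain), then one double aldol/SNAr annulation that closes both pyranone rings C onto the preformed rings A and brings in both rings B. The fluoride helper leaves in that step, the benzyl helpers in the last one.
5. Stereochemistry: C3/C3' (enolisation) and C2/C2' (ring opening and reclosure) stay mobile in the annulation pot, so thermodynamic control should give trans rings and the meso pairing, which is collected by crystallisation.

Key step: step 3

Assumption: the trans,trans meso isomer is taken to be the most stable and least soluble epimer of 9; this rests on conformational reasoning, not on a reported equilibrium.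

**Step 1**
Reactants: 1 1-(2-fluoro-4-hydroxyphenyl)ethan-1-one
Product: 2 1-[4-(benzyloxy)-2-fluorophenyl]ethan-1-one
Conditions: BnBr, K2CO3, acetone, 56 °C
Reagents that add atoms: benzyl bromide BrCc1ccccc1
Why: Williamson ether synthesis (SN2 O-benzylation of the phenoxide); carbonate and phenoxide are too weak to displace the ring fluoride at this temperature, and no stereocentre is formed.

**Step 2**
Reactants: 2 1-[4-(benzyloxy)-2-fluorophenyl]ethan-1-one (two molecules)
Product: 4 1,4-bis[4-(benzyloxy)-2-fluorophenyl]butane-1,4-dione, via lithium enolate 3 (not isolated)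
Conditions: LiN(iPr)2 (1.05 equiv), THF, −78 °C; then CuCl2 (1.1 equiv), DMF, −78 to 23 °C
Reagents that add atoms: none
Why: Oxidative homocoupling of a methyl ketone lithium enolate by divalent copper (CuCl2) should join two α-carbons into the 1,4-diketone, which is the future C3–C3' bond; no stereocentre is formed.

**Step 3**
Reactants: 4 1,4-bis[4-(benzyloxy)-2-fluorophenyl]butane-1,4-dione; 5 4-(benzyloxy)benzaldehyde (two molecules)
Product: 9 meso-(2S,3R,2'R,3'S)-7,7'-bis(benzyloxy)-2,2'-bis[4-(benzyloxy)phenyl]-[3,3'-bichromane]-4,4'-dione, via dilithium bis-enolate 6 (not isolated), via dilithium bis-aldolate 7 (not isolated), via stereorandom tetrabenzyl biflavanone 8 (not isolated)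
Conditions: LiN(iPr)2 (2.1 equiv), THF, −78 °C; 5 (2.1 equiv), −78 to −40 °C; DMPU, −40 to 50 °C; then EtOH, DBU (0.2 equiv), 70 °C; crystallisation
Reagents that add atoms: none
Why: LiN(iPr)2 should convert 4 into the bis-enolate 6, whose C3 and C3' add to the C=O of two molecules of 5 (aldol, C2–C3 and C2'–C3' bonds) to give bis-aldolate 7; on warming with DMPU each alkoxide O1 attacks C8a, ortho to the C4 carbonyl of its own aryl ketone, through a carbonyl-stabilised Meisenheimer adduct that expels fluoride as LiF (O1–C8a bond). The closest known reaction type is the tandem aldol/intramolecular SNAr O-arylation that turns 2-fluoroaryl ketones and aldehydes into chroman-4-ones, here run in both directions on one 1,4-diketone. Each pyranone ring (O1–C2–C3–C4–C4a–C8a) closes as a six-membered ring by addition–elimination, formally a 6-endo-trig conjugate addition of O1 to the C8a=C4a–C4=O unit, whereas attack on the other fluoroarene would need a seven-membered ring. The sequence first gives the stereorandom mixture 8; with DBU in hot ethanol C3 and C3' should epimerise through their enolates and C2 and C2' through reversible E1cB opening to the 2'-oxidochalcone and 6-endo oxa-Michael reclosure, so each ring should settle as the 2,3-trans (diequatorial) isomer. Between the halves, thermodynamic control should favour the meso pairing (2S,3R,2'R,3'S): its centrosymmetric conformer with H3 and H3' anti keeps the two C4 carbonyl dipoles opposed and the two aryl-bearing C2 carbons apart, while the racemic pairing must place like groups gauche; the meso isomer is also expected to be the less soluble one, so its crystallisation from the equilibrating slurry should drain the other epimers. The step needs ring closure to outrun retro-aldol, dehydration and aldol–Tishchenko side reactions: lithium counter-ion and low temperature hold the aldolates, only 2.1 equiv of 5 is used, fluoride is the best SNAr leaving group, and the benzyloxy group at C7 is meta to C8a and so does not deactivate it.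

**Step 4**
Reactants: 9 meso-(2S,3R,2'R,3'S)-7,7'-bis(benzyloxy)-2,2'-bis[4-(benzyloxy)phenyl]-[3,3'-bichromane]-4,4'-dione
Product: 10 (2S,3R,2'R,3'S)-7,7'-dihydroxy-2,2'-bis(4-hydroxyphenyl)-[3,3'-bichromane]-4,4'-dione
Conditions: H2 (1 atm), Pd/C (10 wt%), THF–EtOAc, 23 °C
Reagents that add atoms: none
Why: Hydrogenolysis of the four aryl benzyl ethers over Pd/C is neutral, so it should not epimerise C2 or C3, and at 1 atm it should leave the aryl ketones and the cyclic benzylic C2–O1 ethers intact.

**Compound list**

1 | 1-(2-fluoro-4-hydroxyphenyl)ethan-1-one | CC(=O)c1ccc(O)cc1F | starting material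
2 | 1-[4-(benzyloxy)-2-fluorophenyl]ethan-1-one | CC(=O)c1ccc(OCc2ccccc2)cc1F | intermediate
3 | lithium 1-[4-(benzyloxy)-2-fluorophenyl]ethen-1-olate (enolate of 2, formed in the flask) | [Li+].[O-]C(=C)c1ccc(OCc2ccccc2)cc1F | intermediate
4 | 1,4-bis[4-(benzyloxy)-2-fluorophenyl]butane-1,4-dione | O=C(CCC(=O)c1ccc(OCc2ccccc2)cc1F)c1ccc(OCc2ccccc2)cc1F | intermediate
5 | 4-(benzyloxy)benzaldehyde | O=Cc1ccc(OCc2ccccc2)cc1 | starting material
6 | dilithium (1Z,3Z)-1,4-bis[4-(benzyloxy)-2-fluorophenyl]buta-1,3-diene-1,4-diolate (bis-enolate of 4, formed in the flask) | [Li+].[Li+].[O-]/C(=C\C=C(/[O-])c1ccc(OCc2ccccc2)cc1F)c1ccc(OCc2ccccc2)cc1F | intermediate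
7 | dilithium 2,3-bis[4-(benzyloxy)-2-fluorobenzoyl]-1,4-bis[4-(benzyloxy)phenyl]butane-1,4-diolate (bis-aldolate, mixture of diastereomers, formed in the flask) | [Li+].[Li+].[O-]C(c1ccc(OCc2ccccc2)cc1)C(C(=O)c1ccc(OCc2ccccc2)cc1F)C(C(=O)c1ccc(OCc2ccccc2)cc1F)C([O-])c1ccc(OCc2ccccc2)cc1 | intermediate
8 | 7,7'-bis(benzyloxy)-2,2'-bis[4-(benzyloxy)phenyl]-[3,3'-bichromane]-4,4'-dione as mixture of diastereomers (C2, C3, C2', C3' not yet settled, formed in the flask) | O=C1c2ccc(OCc3ccccc3)cc2OC(c2ccc(OCc3ccccc3)cc2)C1C1C(=O)c2ccc(OCc3ccccc3)cc2OC1c1ccc(OCc2ccccc2)cc1 | intermediate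
9 | meso-(2S,3R,2'R,3'S)-7,7'-bis(benzyloxy)-2,2'-bis[4-(benzyloxy)phenyl]-[3,3'-bichromane]-4,4'-dione (both rings 2,3-trans) | O=C1c2ccc(OCc3ccccc3)cc2O[C@H](c2ccc(OCc3ccccc3)cc2)[C@H]1[C@@H]1C(=O)c2ccc(OCc3ccccc3)cc2O[C@H]1c1ccc(OCc2ccccc2)cc1 | intermediate
10 | (2S,3R,2'R,3'S)-7,7'-dihydroxy-2,2'-bis(4-hydroxyphenyl)-[3,3'-bichromane]-4,4'-dione (meso, both rings 2,3-trans; CNP0231820.1) | O=C1c2ccc(O)cc2O[C@H](c2ccc(O)cc2)[C@H]1[C@@H]1C(=O)c2ccc(O)cc2O[C@H]1c1ccc(O)cc1 | target

**Step count**

Total steps: 4. Longest linear sequence: 4 steps (1 → 2 → 4 → 9 → 10); aldehyde 5 and benzyl bromide are bought.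

**Steps most likely to fail**

Step 3. The aldolates may revert by retro-aldol, dehydrate to arylidene ketones or undergo aldol–Tishchenko hydride transfer before fluoride is displaced. The equilibration may also stop short of the meso isomer, or the ring-opened chalcone may suffer double-bond migration; if the racemic trans,trans pairing proves the more stable, the meso isomer would have to be separated and the rest recycled. The fallback separates ether formation from C–C bond formation and closes the rings through O1–C2 instead. It sets out from 4, whose two fluorides are displaced by hydroxide (KOH, DMSO–H2O, 80 °C) to give 1,4-bis[4-(benzyloxy)-2-hydroxyphenyl]butane-1,4-dione F1. Claisen–Schmidt condensation of F1 with two molecules of 5 (pyrrolidine, EtOH, 78 °C) should give (2E,3E)-1,4-bis[4-(benzyloxy)-2-hydroxyphenyl]-2,3-bis[4-(benzyloxy)benzylidene]butane-1,4-dione F2, which is not isolated but closes under the same conditions by double 6-endo oxa-Michael addition. After the same base equilibration and crystallisation this comes back to the route at 9.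

Step 2. Single-electron oxidation of the enolate may be diverted to α-chlorination by CuCl2 or to self-aldol condensation, so that little dimer forms. The fallback builds the 1,4-diketone by polar C-alkylation instead of radical coupling. It sets out from 2, half of which is α-brominated (CuBr2, EtOAc–CHCl3, 70 °C) to 2-bromo-1-[4-(benzyloxy)-2-fluorophenyl]ethan-1-one F3. F3 is then coupled with a second equivalent of 2 through its zinc enolate (ZnCl2, Et2NH, t-BuOH, toluene, 25 °C), which comes back to the route at 4.

Step 4. Over-reduction may compete with cleavage of the last benzyl ether, either by hydrogenolysis of the benzylic C2–O1 bond or by reduction of the aryl ketone, and the poorly soluble substrate may stall on the catalyst. The fallback replaces hydrogenolysis by Lewis acid-mediated dealkylation. It sets out from 9, which is treated with BCl3 and pentamethylbenzene as cation scavenger in CH2Cl2 at −78 °C, and comes back to the route at 10; no new compound lies on this way (F0).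

**Further compounds**

F1 | step 3 | 1,4-bis[4-(benzyloxy)-2-hydroxyphenyl]butane-1,4-dione | O=C(CCC(=O)c1ccc(OCc2ccccc2)cc1O)c1ccc(OCc2ccccc2)cc1O
F2 | step 3 | (2E,3E)-1,4-bis[4-(benzyloxy)-2-hydroxyphenyl]-2,3-bis[4-(benzyloxy)benzylidene]butane-1,4-dione | O=C(c1ccc(OCc2ccccc2)cc1O)/C(=C/c1ccc(OCc2ccccc2)cc1)C(=C/c1ccc(OCc2ccccc2)cc1)\C(=O)c1ccc(OCc2ccccc2)cc1O
F3 | step 2 | 2-bromo-1-[4-(benzyloxy)-2-fluorophenyl]ethan-1-one | O=C(CBr)c1ccc(OCc2ccccc2)cc1F
F0 | step 4 | none | none
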